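**Retrosynthetic overview**

1. The interflavan C4–C6 bond is made last: an acid-ionised (2R,3S,4R)-flavan-3,4-diol (leucofisetinidin) is trapped by (2R,3S)-fisetinidol, as in proanthocyanidin biosynthesis; no ring is formed here.
2. Both halves come from one dihydroflavonol, (2R,3R)-fustin tribenzyl ether: C-4 hydride reduction gives the diol, and reduction plus C-4 hydrogenolysis gives fisetinidol.
3. Ring C is the only ring made, formed once and used for both halves: the chalcone 2'-OH attacks C-β of an (αR,βS)-chalcone epoxide, the chalcone-isomerase O–C2 closure on a substrate already at the 3-hydroxylated level.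
4. Both stereocentres come from one catalytic asymmetric epoxidation of the free 2'-hydroxychalcone.
5. The chalcone comes from Claisen–Schmidt condensation of a ring A acetophenone and a ring B benzaldehyde, both bought as benzyl ethers.

Assumptions: the SMILES is read with the upper unit (2R,3S,4R), 2,3-trans-3,4-trans. 1-[4-(Benzyloxy)-2-hydroxyphenyl]ethan-1-one (1) and 3,4-bis(benzyloxy)benzaldehyde (2) are taken as catalogue chemicals.

**Step 1**
Reactants: 1 1-[4-(benzyloxy)-2-hydroxyphenyl]ethan-1-one; 2 3,4-bis(benzyloxy)benzaldehyde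
Product: 3 (E)-1-[4-(benzyloxy)-2-hydroxyphenyl]-3-[3,4-bis(benzyloxy)phenyl]prop-2-en-1-one (4',3,4-tri-O-benzylbutein)
Conditions: KOH (50% aq.), EtOH, rt, 48 h; then cold 1 M HCl
Reagents that add atoms: none
Why: Claisen–Schmidt (crossed aldol) condensation in which the acetophenone enolate adds to the non-enolisable aldehyde and E1cB dehydration gives only the conjugated (E)-enone, the 2'-phenoxide not cyclising in strong base; no stereocentre is formed.

**Step 2**
Reactants: 3 (E)-2'-hydroxychalcone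
Product: 5 (2R,3R)-7-(benzyloxy)-2-[3,4-bis(benzyloxy)phenyl]-3-hydroxy-2,3-dihydro-4H-chromen-4-one (7,3',4'-tri-O-benzylfustin, 2,3-trans), via (αR,βS)-epoxychalcone 4 (not isolated)
Conditions: (S)-α,α-bis(3,5-dimethylphenyl)prolinol (30 mol%), TBHP (1.1 equiv, decane), toluene–methylcyclohexane, 4 °C, 3–5 d; then DBU (0.1 equiv), THF, 0 °C, 1 h, argon; recrystallise (EtOAc–hexane)
Reagents that add atoms: tert-butyl hydroperoxide, CC(C)(C)OO
Why: Proposed new method: in a non-ionising medium the 2'-OH stays hydrogen-bonded to the carbonyl, which blocks oxa-Michael closure and racemic Algar–Flynn–Oyamada chemistry while activating the enone, so the bifunctional amino alcohol can deliver tert-butyl peroxide to one face of C-β and close the (αR,βS)-epoxide (Weitz–Scheffer epoxidation; the (S)-catalyst is, as recalled, the antipode that gives (αR,βS)-chalcone oxides, otherwise the (R)-catalyst is used), and catalytic DBU then frees the phenoxide, which opens the benzylic C-β–O bond by 6-exo-tet SN2 attack with inversion, so that C-2 (R) and C-3 (R, the retained C-α–O bond) are both set and 2,3-trans ring C arises from the same O-to-C-β bond that chalcone isomerase makes; the closest known reactions are prolinol/TBHP epoxidation of chalcones without a free 2'-OH and base-induced cyclisation of 2'-hydroxychalcone epoxides (made with dimethyldioxirane) to trans-3-hydroxyflavanones.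

**Step 3**
Reactants: 5 7,3',4'-tri-O-benzylfustin (about one fifth of the batch)
Product: 6 (2R,3R)-2-(3,4-dihydroxyphenyl)-3,7-dihydroxy-2,3-dihydro-4H-chromen-4-one ((2R,3R)-fustin)
Conditions: H2 (1 atm), 10% Pd/C, EtOAc–MeOH (1:1), rt, 3 h
Reagents that add atoms: none
Why: Hydrogenolysis of the three O-benzyl ethers under neutral conditions, where the electron-rich aryl ketone, the 3-OH and the cyclic C2–O1 bond are left alone, so C-2 and C-3 are unchanged.

**Step 4**
Reactants: 5 7,3',4'-tri-O-benzylfustin (about four fifths of the batch)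
Product: 8 (2R,3S)-2-(3,4-dihydroxyphenyl)chromane-3,7-diol ((2R,3S)-fisetinidol), via tribenzyl flavan-3,4-diol 7 (not isolated)
Conditions: NaBH4 (2 equiv), THF–EtOH (1:1), 0 °C, 1 h; then AcOH (to pH 4), 10% Pd/C, H2 (1–3 atm), rt, 16 h
Reagents that add atoms: none
Why: NaBH4 reduces the C-4 ketone (the counterpart of dihydroflavonol 4-reductase) mainly to the all-equatorial 3,4-trans diol, and acid-assisted benzylic hydrogenolysis over Pd/C then removes the benzyl ethers and the C-4 hydroxyl, which is activated by the para 7-oxygen and ortho O-1 (the counterpart of leucoanthocyanidin reductase); C-2 and C-3 are untouched, the C-3 descriptor changing from R to S only because C-4 loses CIP priority.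

**Step 5**
Reactants: 6 (2R,3R)-fustin (1 equiv); 8 (2R,3S)-fisetinidol (4 equiv)
Product: 10 (2R,3S,4R)-2-(3,4-dihydroxyphenyl)-4-[(2R,3S)-2-(3,4-dihydroxyphenyl)-3,7-dihydroxychroman-6-yl]chromane-3,7-diol (the target), via mollisacacidin 9 (not isolated)
Conditions: 6, NaBH4 (4 equiv), EtOH, 0 °C to rt, 1 h, argon; then 8, aq. HCl to 0.1 M (EtOH–H2O), rt, 16 h, argon; Sephadex LH-20 (EtOH), excess 8 recovered
Reagents that add atoms: none
Why: In 0.1 M HCl the 4-OH of the diol ionises to the C-4 benzylic cation/para-quinone methide stabilised by the 7-OH, which C-6 of 8 (para to O-1, ortho to 7-OH, less hindered than C-8) traps in an SN1 Friedel–Crafts-type alkylation with attack anti to the 3-OH, giving the 3,4-trans (4R, 4α) bond as the major isomer; this is the acid-catalysed flavan-3,4-diol/flavan-3-ol condensation presumed for proanthocyanidin biosynthesis, and excess 8 suppresses self-condensation.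

**Compound list**

1 | 1-[4-(benzyloxy)-2-hydroxyphenyl]ethan-1-one | CC(=O)c1ccc(OCc2ccccc2)cc1O | starting material
2 | 3,4-bis(benzyloxy)benzaldehyde | O=Cc1ccc(OCc2ccccc2)c(OCc2ccccc2)c1 | starting material
3 | (E)-1-[4-(benzyloxy)-2-hydroxyphenyl]-3-[3,4-bis(benzyloxy)phenyl]prop-2-en-1-one | O=C(/C=C/c1ccc(OCc2ccccc2)c(OCc2ccccc2)c1)c1ccc(OCc2ccccc2)cc1O | intermediate
4 | [4-(benzyloxy)-2-hydroxyphenyl]{(2R,3S)-3-[3,4-bis(benzyloxy)phenyl]oxiran-2-yl}methanone, the (αR,βS)-epoxide of 3 | O=C(c1ccc(OCc2ccccc2)cc1O)[C@@H]1O[C@H]1c1ccc(OCc2ccccc2)c(OCc2ccccc2)c1 | intermediate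
5 | (2R,3R)-7-(benzyloxy)-2-[3,4-bis(benzyloxy)phenyl]-3-hydroxy-2,3-dihydro-4H-chromen-4-one (2,3-trans) | O=C1c2ccc(OCc3ccccc3)cc2O[C@H](c2ccc(OCc3ccccc3)c(OCc3ccccc3)c2)[C@H]1O | intermediate
6 | (2R,3R)-2-(3,4-dihydroxyphenyl)-3,7-dihydroxy-2,3-dihydro-4H-chromen-4-one, (2R,3R)-fustin | O=C1c2ccc(O)cc2O[C@H](c2ccc(O)c(O)c2)[C@H]1O | intermediate
7 | (2R,3S,4R)-7-(benzyloxy)-2-[3,4-bis(benzyloxy)phenyl]chromane-3,4-diol (2,3-trans-3,4-trans) | c1ccccc1COc1ccc2c(c1)O[C@H](c1ccc(OCc3ccccc3)c(OCc3ccccc3)c1)[C@@H](O)[C@@H]2O | intermediate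
8 | (2R,3S)-2-(3,4-dihydroxyphenyl)chromane-3,7-diol, (2R,3S)-fisetinidol | Oc1ccc2c(c1)O[C@H](c1ccc(O)c(O)c1)[C@@H](O)C2 | intermediate
9 | (2R,3S,4R)-2-(3,4-dihydroxyphenyl)chromane-3,4,7-triol, mollisacacidin (2,3-trans-3,4-trans) | Oc1ccc2c(c1)O[C@H](c1ccc(O)c(O)c1)[C@@H](O)[C@@H]2O | intermediate
10 | (2R,3S,4R)-2-(3,4-dihydroxyphenyl)-4-[(2R,3S)-2-(3,4-dihydroxyphenyl)-3,7-dihydroxychroman-6-yl]chromane-3,7-diol | Oc1ccc2c(c1)O[C@H](c1ccc(O)c(O)c1)[C@@H](O)[C@@H]2c1cc2c(cc1O)O[C@H](c1ccc(O)c(O)c1)[C@@H](O)C2 | target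

**Totals**

Total step count: 5. Longest linear sequence: 4 (steps 1, 2, 4, 5; step 3 is a one-step branch from 5).

**Steps most likely to fail**

Step 2 is the riskiest. The electron-rich enone may epoxidise slowly, the amine may ionise the phenol and divert material to the racemic flavanone, the ee may be modest, and 5-exo closure or over-oxidation to the flavonol can compete. The fallback masks the phenol and uses a polyamino-acid epoxidation with good precedent on 2'-alkoxychalcones. It sets out from 1: O-allylation (allyl bromide, K2CO3, DMF, 60 °C) gives 1-[2-(allyloxy)-4-(benzyloxy)phenyl]ethan-1-one F1. Claisen–Schmidt condensation with 2 (KOH, EtOH, rt) gives (E)-1-[2-(allyloxy)-4-(benzyloxy)phenyl]-3-[3,4-bis(benzyloxy)phenyl]prop-2-en-1-one F2. Julia–Colonna epoxidation (poly-L-leucine, urea–hydrogen peroxide, DBU, THF, rt) gives [2-(allyloxy)-4-(benzyloxy)phenyl]{(2R,3S)-3-[3,4-bis(benzyloxy)phenyl]oxiran-2-yl}methanone F3. Pd(PPh3)4 (5 mol%), K2CO3, MeOH, rt then removes the allyl group, and the freed phenoxide closes ring C in the same flask. The fallback comes back to the route at 5.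

Step 5 can give the 4β epimer, some (4→8) isomer, trimers and self-condensed diol alongside the wanted dimer.

Step 4 can over-reduce (hydrogenolysis of the ring C C2–O1 bond to a 1,3-diarylpropan-2-ol) or stall at the diol. The fallback removes the C-4 oxygen by ionic hydrogenation before the phenols are freed. It sets out from 5: NaBH4 (THF–EtOH, 0 °C) gives 7, this time isolated. Et3SiH (5 equiv) and TFA (5 equiv) in CH2Cl2 at −20 °C give (2R,3S)-7-(benzyloxy)-2-[3,4-bis(benzyloxy)phenyl]chroman-3-ol F4. Neutral hydrogenolysis (H2, Pd(OH)2/C, EtOAc–MeOH, rt) removes the benzyl ethers, and the fallback comes back to the route at 8.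

**Further compounds**

F1 | step 2 | 1-[2-(allyloxy)-4-(benzyloxy)phenyl]ethan-1-one | CC(=O)c1ccc(OCc2ccccc2)cc1OCC=C
F2 | step 2 | (E)-1-[2-(allyloxy)-4-(benzyloxy)phenyl]-3-[3,4-bis(benzyloxy)phenyl]prop-2-en-1-one | O=C(/C=C/c1ccc(OCc2ccccc2)c(OCc2ccccc2)c1)c1ccc(OCc2ccccc2)cc1OCC=C
F3 | step 2 | [2-(allyloxy)-4-(benzyloxy)phenyl]{(2R,3S)-3-[3,4-bis(benzyloxy)phenyl]oxiran-2-yl}methanone | O=C(c1ccc(OCc2ccccc2)cc1OCC=C)[C@@H]1O[C@H]1c1ccc(OCc2ccccc2)c(OCc2ccccc2)c1
F4 | step 4 | (2R,3S)-7-(benzyloxy)-2-[3,4-bis(benzyloxy)phenyl]chroman-3-ol | c1ccccc1COc1ccc2c(c1)O[C@H](c1ccc(OCc3ccccc3)c(OCc3ccccc3)c1)[C@@H](O)C2
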